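If this flask has to be stopped at its best moment, I count its age in turnovers of the starting material, so the clock I carry is the half-life of the starting material as its overall fall shows it.

| flask | starting material | protic impurity | remark | time |
|---|---|---|---|---|
| Wednesday's | 0.033 M | 0.033 M | run made earlier |  |
| flask | 0.066 M | 0.0330 M |  | 2.0 h |

- Wednesday's (time / min: ring / %, starting material / %): 2.00: 10.4, 87.2; 6.00: 26.0, 65.0; 10.0: 35.6, 50.9; 15.0: 43.5, 33.0; 20.0: 48.6, 26.1; 30.0: 47.6, 12.7; 40.0: 46.0, 6.9

(scatter of a reading: 1 percentage point)

- a species is counted by the starting material in it: one open dimer counts as two
- a species is counted by the starting material in it: one open trimer counts as three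
- steps that have been proposed: ring <-> isomer of the product; starting material + open dimer -> open trimer; starting material + protic impurity -> quenched substrate; 2 starting material -> open dimer; starting material -> ring

* when, up to 2.0 h, the flask holds most ring
* the amount of ring, in percent of the starting material charged, at that time

From the first to the last reading of Wednesday's run, the starting material falls with a constant of 0.0668 min⁻¹, which gives a half-life of 10.4 min.

My first way to the peak uses the ring readings. They are highest between 20.0 min and 30.0 min, and the midpoint, 25.0 min, is 2.41 half-lives.

My second way uses the fact that ring stops rising when it is made as fast as it fades. The readings at 6.00 min in Wednesday's run put ring at 0.743 of the starting material consumed, and I call the rest the side loss. The last two ring readings then give a fading constant of 0.0138 min⁻¹. The balance falls at 13.5 % starting material, which is 2.89 half-lives.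

The two ways part, and I distrust the second, because it rests on a fall of 1.6 percentage points between two readings whose scatter is 1 point each. I keep 2.41.

This flask holds twice the starting material on the same impurity charge. If the side loss is a pseudo-first-order quench by the impurity, the clock stays, and I expect the peak near 25.0 min.

The forecast gives 0.42 h and 49 %, on the ground that “The side loss stays first-order throughout, which points to quench by the impurity”.

The flask peaks at 0.438 h with 48.5 % ring.

    ring ⇌ isomer of the product (K = 2.00, k = 3.90 × 10⁻⁴ s⁻¹)
    starting material + open dimer → open trimer (k = 0.0250 L mol⁻¹ s⁻¹)
    starting material + protic impurity → quenched substrate (k = 0.00600 L mol⁻¹ s⁻¹)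
    2 starting material → open dimer (k = 6.00 × 10⁻⁴ L mol⁻¹ s⁻¹)
    starting material → ring (k = 9.60 × 10⁻⁴ s⁻¹)

On my clock, the flask's peak comes at 2.53 half-lives. Ring in the flask is made 3.56 times faster than it is used up at 0.166 h, each step taken net, and that ratio is 0.0299 at 2.00 h. A second flask with the same charges, stopped at 50 min, is 4.81 half-lives old, where the clock leaves 3.57 % starting material and that flask holds 3.17 %.

(The earlier runs and the new flask were generated by integration with constants of no real substance, noise included.)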